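Price the coupling partner before anything else, and read the catalyst from its two ends afterwards.

| setting | spring | midnight | summer | flask |
|---|---|---|---|---|
| left-handed substrate | 16 mM | 16 mM | 16 mM | 16 mM |
| right-handed substrate | 16 mM | 16 mM | 16 mM | 16 mM |
| coupling partner | 12.8 mM | 12.8 mM | 19 mM | 12.8 mM |
| protic impurity | 8 mM | 32 mM | 16 mM | 16.0 mM |
| catalyst | 0.40 mM | 0.40 mM | 0.40 mM | 0.40 mM |
| added ligand | 0.30 mM | 0.30 mM | 0.30 mM | 0.30 mM |
| remark | run made earlier | run made earlier | run made earlier |  |

| run | time / d | left-handed product / % |
|---|---|---|
| spring | 1.25 | 19.5 |
| spring | 4.00 | 25.0 |
| spring | 8.00 | 27.1 |
| spring | 10.0 | 24.9 |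
| spring | 15.0 | 25.2 |
| spring | 20.0 | 23.9 |
| midnight | 1.67 | 17.9 |
| midnight | 2.50 | 16.9 |
| midnight | 4.00 | 18.1 |
| midnight | 8.00 | 18.8 |
| midnight | 12.0 | 18.5 |
| midnight | 20.0 | 17.1 |
| summer | 1.67 | 27.7 |
| summer | 5.00 | 30.2 |
| summer | 10.0 | 31.7 |
| summer | 15.0 | 29.5 |
| summer | 20.0 | 31.7 |

(standard deviation of a reading: 1 percentage point)

- catalyst is single-handed; left-handed substrate and right-handed substrate are mirror images of each other, charged as a racemate, each of them at the stated concentration
- no earlier run changes the charge of catalyst; that part of a forecast is a guess

* apparent order in coupling partner when 10% of the left-handed substrate and right-handed substrate together are converted (percent change of the rate of making left-handed product for one percent more coupling partner charged)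
* apparent order in catalyst when 10% of the left-handed substrate and right-handed substrate together are converted (percent change of the rate of making left-handed product for one percent more catalyst charged)
* factor on the rate of making left-handed product when 10% of the left-handed substrate and right-handed substrate together are converted if catalyst is charged twice over

**Where does the left-handed product stop, and why suspect the partner?** In the spring run it levels at 8.07 mM and in the midnight run at 5.72 mM, lower with more impurity. The summer run has more partner and also more impurity than the spring run, and it still levels higher, at 9.85 mM, so I take the partner as the limiting reagent.

**What do you carry to the flask?** I carry the partner price: partner charged per unit of left-handed product finally made. The runs read 1.59 at the spring impurity and 2.24 at the midnight impurity. Solving at both ends and joining them with a straight line gives a slope of 0.0271 /mM. The line puts the price at the flask's impurity at 1.80, and at zero impurity at 1.37.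

**How does that give the order in partner?** The line splits the spending into coupling and quench, so I reckon that converting 3.20 mM in the flask costs 4.21 mM of partner and leaves 8.59 mM. If the rate is first order in partner and this spending stays the same when the charge moves a little, the order is charge over remainder, 1.49.

**And the catalyst? No run varied it.** Then I bracket it, taking the rate as proportional to the catalyst not held by ligand. If the ligand binds nothing, the order is 1 and doubling gives a factor of 2. If it titrates catalyst completely, the order is 4.00 and the factor 5.00. As a guess, I commit to the geometric means, 2.00 and 3.16.

The forecast gives an order in partner of 1.5, and for the catalyst an order of 1 and a factor of 2, saying “Catalyst only changes the clock, so I guess first order and a doubling”; it stands with me on the partner and differs on the catalyst.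

The flask gives an order in partner of 1.6, an order in catalyst of 1.7 and a factor of 2.96 for twice the catalyst.

    coupling partner + catalyst + left-handed substrate → catalyst + left-handed product (k = 12000 /M²/h)
    coupling partner + catalyst + right-handed substrate → catalyst + right-handed product (k = 2800 /M²/h)
    catalyst + added ligand ⇌ idle complex (K = 10000 /M, k = 2000 /M/h)
    coupling partner + protic impurity → quenched reagent (k = 1.10 /M/h)

At 0.422 d in the flask, the half-life of the partner by left-handed coupling is 0.97 d and by quench 1.8 d, a ratio of 1.88, and at 20.0 d the partner stands at 0% with 7.12 mM of left-handed product and 3.62 mM of quenched reagent. That is a price in the flask of 1.80 against my 1.80, while the summer run, at the same impurity but with more partner, reads 1.93.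

(The readings are calculated with made-up constants, and the scatter is random.)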